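**Plan**
- Cuts, in order: the two O–CH2OMe acetals; the ring bond between the Z-alkene carbon and ring B; the ester C–O bond at the pentyl-bearing carbinol; the ring A carbon–oxygen bond of the diaryl ether.
- Enabling feature: in ring B the alkenyl-bearing carbon sits between the carbon carrying the aryloxy oxygen and the carbon carrying the formyl group, and its bond to the alkene is one of the twelve ring bonds. A bromide on that carbon is activated by the ortho formyl group, and the alkene can arrive as a boronate whose Z geometry is already settled.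
- Forward: rings A and B are bought as benzenes and joined through oxygen. The C9 chain is grown from hexanal, then acid and alcohol are joined as an ester. The only ring formed, the 12-membered lactone, closes last but one, and a single acid step frees the phenol and the allylic alcohol.
- Stereochemistry: both carbinol centres (S,S, syn) come from one reagent-controlled (Z)-γ-alkoxyallylboration of hexanal. The Z-alkene comes from a rhodium-catalysed trans-hydroboration of a terminal alkyne and is carried through with retention.

Key step: step 13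

Remark: both carbinol carbons read as S from the SMILES, which is the syn (threo) 1,2-diol pattern; allyl methoxymethyl ether 1 is taken as a catalogue compound.

**Step 1**
Reactants: 1 allyl methoxymethyl ether; 2 hexanal
Product: 6 (3S,4S)-3-(methoxymethoxy)non-1-en-4-ol, via Z-alkoxyallyllithium 3 (not isolated), via Z-alkoxyallylborane 4 (not isolated), via borinate 5 (not isolated)
Conditions: 1, s-BuLi, THF, −78 °C; (+)-Ipc2BOMe [from (−)-α-pinene], −78 °C; BF3·OEt2, then 2, −78 °C to rt; 3 M NaOH, 30% H2O2, rt
Reagents that add atoms: none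
Why: Brown (Z)-γ-alkoxyallylboration, in which internal O–Li chelation fixes the Z geometry of 3 and hence of 4, the chair-like Zimmerman–Traxler transition state turns that geometry into the syn relationship, and the isopinocampheyl groups derived from (−)-α-pinene steer allyl transfer to the Re face of hexanal, which should set C3 and C4 as S,S in one operation.

**Step 2**
Reactants: 6 (3S,4S)-3-(methoxymethoxy)non-1-en-4-ol
Product: 7 (3S,4S)-3-(methoxymethoxy)-4-(triethylsilyloxy)non-1-ene
Conditions: TESCl, imidazole, CH2Cl2, 0 °C to rt
Reagents that add atoms: triethylsilyl chloride, CC[Si](Cl)(CC)CC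
Why: Routine silylation of a secondary alcohol, with the triethylsilyl group chosen because it should outlast ozone, carbonate in methanol and the borane yet leave under acid too weak to touch the MOM acetal.

**Step 3**
Reactants: 7 (3S,4S)-3-(methoxymethoxy)-4-(triethylsilyloxy)non-1-ene
Product: 9 (2R,3S)-2-(methoxymethoxy)-3-(triethylsilyloxy)octanal, via ozonide 8 (not isolated)
Conditions: O3, CH2Cl2, −78 °C; PPh3, −78 °C to rt
Reagents that add atoms: ozone, [O-][O+]=O
Why: Ozonolysis with reductive work-up (Criegee sequence) cleaves the only C=C bond, and the cold, neutral conditions should leave the silyl ether, the acetal and the new α-alkoxy aldehyde centre unchanged (the descriptor at C2 changes only through CIP priorities).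

**Step 4**
Reactants: 9 (2R,3S)-2-(methoxymethoxy)-3-(triethylsilyloxy)octanal
Product: 10 (3S,4S)-3-(methoxymethoxy)-4-(triethylsilyloxy)non-1-yne
Conditions: dimethyl (1-diazo-2-oxopropyl)phosphonate, K2CO3, MeOH, 0 °C to rt
Reagents that add atoms: dimethyl (1-diazo-2-oxopropyl)phosphonate, COP(=O)(OC)C(=[N+]=[N-])C(C)=O
Why: Seyferth–Gilbert homologation in its Ohira–Bestmann form, in which the diazomethylphosphonate anion adds to the aldehyde and the alkylidene carbene left after loss of phosphate and N2 undergoes a 1,2-hydrogen shift, under a base mild enough that α-alkoxy aldehydes normally keep their configuration.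

**Step 5**
Reactants: 10 (3S,4S)-3-(methoxymethoxy)-4-(triethylsilyloxy)non-1-yne
Product: 11 2-[(1Z,3S,4S)-3-(methoxymethoxy)-4-(triethylsilyloxy)non-1-en-1-yl]-4,4,5,5-tetramethyl-1,3,2-dioxaborolane
Conditions: HBpin, [Rh(cod)Cl]2 (1.5 mol %), P(i-Pr)3 (6 mol %), Et3N, cyclohexane, rt; 10 in slight excess over HBpin
Reagents that add atoms: pinacolborane, CC1(C)OBOC1(C)C
Why: Rhodium-catalysed formal trans-hydroboration of a terminal alkyne, in which the alkyne hydrogen migrates to give a rhodium vinylidene, boryl transfer to its α-carbon and C–H reductive elimination place boron cis to the chain, and the bulky, basic P(i-Pr)3 together with Et3N favours this path over ordinary syn addition.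

**Step 6**
Reactants: 11 Z-alkenylboronate silyl ether
Product: 12 (1Z,3S,4S)-3-(methoxymethoxy)-1-(4,4,5,5-tetramethyl-1,3,2-dioxaborolan-2-yl)non-1-en-4-ol
Conditions: PPTS (0.2 equiv), MeOH/CH2Cl2, 0 °C to rt; used at once
Reagents that add atoms: none
Why: Acid-catalysed methanolysis of the triethylsilyl ether is far faster than cleavage of an alkyl MOM ether, fluoride is avoided for the sake of boron, and the chelating pinacol should keep boron from being taken over by the freed δ-hydroxyl.

**Step 7**
Reactants: 13 5-hydroxy-2-methoxybenzaldehyde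
Product: 14 2-bromo-3-hydroxy-6-methoxybenzaldehyde
Conditions: Br2 (1.05 equiv), NaOAc, AcOH, 15 °C to rt
Reagents that add atoms: bromine, BrBr
Why: Electrophilic aromatic bromination ruled by the free hydroxyl, whose para position is blocked by the methoxy-bearing carbon and whose ortho carbon next to the formyl group is the one attacked, as 3-hydroxybenzaldehydes such as isovanillin and gentisaldehyde do, so bromine should end up between the hydroxyl and formyl carbons.

**Step 8**
Reactants: 14 2-bromo-3-hydroxy-6-methoxybenzaldehyde; 15 [3-(methoxycarbonyl)-4-methylphenyl]boronic acid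
Product: 16 methyl 5-(2-bromo-3-formyl-4-methoxyphenoxy)-2-methylbenzoate
Conditions: Cu(OAc)2 (1.5 equiv), pyridine (5 equiv), 4 Å molecular sieves, CH2Cl2, dry air, rt; 15 (2 equiv)
Reagents that add atoms: none
Why: Chan–Lam O-arylation, in which phenoxide and the aryl group from boron meet on copper and reductive elimination from trivalent copper forms the diaryl ether at room temperature, conditions under which ortho-halogenated phenols couple and the C–Br bond, aldehyde and ester are left alone.

**Step 9**
Reactants: 16 methyl 5-(2-bromo-3-formyl-4-methoxyphenoxy)-2-methylbenzoate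
Product: 17 methyl 5-(2-bromo-3-formyl-4-hydroxyphenoxy)-2-methylbenzoate
Conditions: BCl3 (1.5 equiv), CH2Cl2, −78 to 0 °C; aq. NaHCO3
Reagents that add atoms: none
Why: Chelation-assisted ether cleavage, in which BCl3 ties the formyl oxygen and the neighbouring methoxy oxygen into a six-membered chelate and chloride removes the methyl group, carried out on this robust intermediate so that no strong Lewis acid is needed once the allylic oxygen and the macrocycle exist.

**Step 10**
Reactants: 17 methyl 5-(2-bromo-3-formyl-4-hydroxyphenoxy)-2-methylbenzoate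
Product: 18 methyl 5-[2-bromo-3-formyl-4-(methoxymethoxy)phenoxy]-2-methylbenzoate
Conditions: MOMCl, i-Pr2NEt, CH2Cl2, 0 °C to rt
Reagents that add atoms: chloromethyl methyl ether, COCCl
Why: Standard O-alkylation of a salicylaldehyde-type phenol with MOMCl, which gives the phenol the same base-stable, acid-labile acetal as the allylic oxygen and so allows one common release at the end.

**Step 11**
Reactants: 18 methyl 5-[2-bromo-3-formyl-4-(methoxymethoxy)phenoxy]-2-methylbenzoate
Product: 19 5-[2-bromo-3-formyl-4-(methoxymethoxy)phenoxy]-2-methylbenzoic acid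
Conditions: LiOH·H2O (3 equiv), THF/H2O 3:1, rt to 40 °C; 0.5 M HCl to pH 4, 0 °C
Reagents that add atoms: lithium hydroxide, [Li+].[OH-]
Why: Plain saponification of a methyl benzoate, tolerated because the aldehyde has no α-hydrogen and the MOM ether is base-stable, with cold acidification only to pH 4 to spare the aryl acetal.

**Step 12**
Reactants: 19 diaryl ether acid; 12 hydroxy Z-alkenylboronate
Product: 21 seco ester (1Z,3S,4S)-3-(methoxymethoxy)-1-(4,4,5,5-tetramethyl-1,3,2-dioxaborolan-2-yl)non-1-en-4-yl 5-[2-bromo-3-formyl-4-(methoxymethoxy)phenoxy]-2-methylbenzoate, via mixed anhydride 20 (not isolated)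
Conditions: 19, 2,4,6-trichlorobenzoyl chloride, Et3N, toluene, rt; then 12, DMAP, toluene, rt
Reagents that add atoms: none
Why: Yamaguchi esterification, in which DMAP opens 20 at the less shielded toluoyl carbonyl and the acylpyridinium acylates the secondary alcohol through its O–H bond only, so C4 keeps its configuration while boronate, bromide, aldehyde and acetals stay inert.

**Step 13**
Reactants: 21 seco ester
Product: 22 bis-MOM macrolactone (12-membered ring, Z-alkene, S,S)
Conditions: Pd2(dba)3 (5 mol %), SPhos (2-dicyclohexylphosphino-2',6'-dimethoxybiphenyl, 20 mol %), K3PO4 (3 equiv), degassed THF/H2O 20:1, 60 °C; 21 added by syringe pump over 12 h, final 1 mM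
Reagents that add atoms: none
Why: Zerovalent palladium bearing SPhos inserts into the ring B C–Br bond, which the ortho formyl group renders electron-poor, phosphate and water turn the pinacol boronate into a hydroxyboronate that passes its alkenyl carbon to palladium with retention, and reductive elimination makes the aryl–alkenyl bond. The closest known reaction type is the intramolecular Suzuki–Miyaura macrocyclization of alkenylboron reagents with aryl or alkenyl halides, an established route to medium and large rings, 12-membered lactones included. The one ring closes as a 12-membered macrolactone by C(sp2)–C(sp2) reductive elimination from a 13-membered palladacycle, with the meta-bridged ring A, the ortho-bridged ring B and the cis alkene already bending the chain towards closure. No stereocentre is created, since the two carbinol centres are spectators (the allylic oxygen is an acetal and a poor leaving group, so π-allyl ionisation is not expected) and the alkene geometry is simply carried over from 21. The step needs ring closure to beat chain growth and protodeboronation, which slow addition into a dilute catalyst solution should secure. It also needs the Z geometry to survive, which the bulky, electron-rich biaryl phosphine should help by speeding insertion and reductive elimination at the doubly ortho-substituted carbon and leaving the alkenylpalladium little time to isomerise.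

**Step 14**
Reactants: 22 bis-MOM macrolactone
Product: 23 target CNP0238900.1
Conditions: 3 M aq. HCl/THF 1:3, 40 °C
Reagents that add atoms: none
Why: Acid hydrolysis of both formaldehyde acetals breaks bonds only at the acetal carbons, so the allylic stereocentre is untouched, and ionisation of the freed allylic alcohol should be disfavoured by the formyl-bearing ring and the adjacent acyloxy group, as in the usual final MOM removal from benzo-fused macrolactones.

**Compound list**
1 | allyl methoxymethyl ether | C=CCOCOC | starting material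
2 | hexanal | CCCCCC=O | starting material
3 | (Z)-3-(methoxymethoxy)allyllithium | [Li]C/C=C\OCOC | intermediate
4 | [(Z)-3-(methoxymethoxy)allyl]bis(isopinocampheyl)borane, Ipc from (−)-α-pinene | COCO/C=C\CB([C@H]1C[C@H]2C[C@@H]([C@@H]1C)C2(C)C)[C@H]1C[C@H]2C[C@@H]([C@@H]1C)C2(C)C | intermediate
5 | bis(isopinocampheyl)borinate of 6 | CCCCC[C@H](OB([C@H]1C[C@H]2C[C@@H]([C@@H]1C)C2(C)C)[C@H]1C[C@H]2C[C@@H]([C@@H]1C)C2(C)C)[C@@H](OCOC)C=C | intermediate
6 | (3S,4S)-3-(methoxymethoxy)non-1-en-4-ol | CCCCC[C@H](O)[C@@H](OCOC)C=C | intermediate
7 | (3S,4S)-3-(methoxymethoxy)-4-(triethylsilyloxy)non-1-ene | CCCCC[C@H](O[Si](CC)(CC)CC)[C@@H](OCOC)C=C | intermediate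
8 | secondary ozonide (1,2,4-trioxolane) of 7 | CCCCC[C@H](O[Si](CC)(CC)CC)[C@@H](OCOC)C1OCOO1 | intermediate
9 | (2R,3S)-2-(methoxymethoxy)-3-(triethylsilyloxy)octanal | CCCCC[C@H](O[Si](CC)(CC)CC)[C@@H](OCOC)C=O | intermediate
10 | (3S,4S)-3-(methoxymethoxy)-4-(triethylsilyloxy)non-1-yne | CCCCC[C@H](O[Si](CC)(CC)CC)[C@@H](OCOC)C#C | intermediate
11 | 2-[(1Z,3S,4S)-3-(methoxymethoxy)-4-(triethylsilyloxy)non-1-en-1-yl]-4,4,5,5-tetramethyl-1,3,2-dioxaborolane | CCCCC[C@H](O[Si](CC)(CC)CC)[C@@H](OCOC)/C=C\B1OC(C)(C)C(C)(C)O1 | intermediate
12 | (1Z,3S,4S)-3-(methoxymethoxy)-1-(4,4,5,5-tetramethyl-1,3,2-dioxaborolan-2-yl)non-1-en-4-ol | CCCCC[C@H](O)[C@@H](OCOC)/C=C\B1OC(C)(C)C(C)(C)O1 | intermediate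
13 | 5-hydroxy-2-methoxybenzaldehyde | COc1ccc(O)cc1C=O | starting material
14 | 2-bromo-3-hydroxy-6-methoxybenzaldehyde | COc1ccc(O)c(Br)c1C=O | intermediate
15 | [3-(methoxycarbonyl)-4-methylphenyl]boronic acid | COC(=O)c1cc(B(O)O)ccc1C | starting material
16 | methyl 5-(2-bromo-3-formyl-4-methoxyphenoxy)-2-methylbenzoate | COC(=O)c1cc(ccc1C)Oc1ccc(OC)c(C=O)c1Br | intermediate
17 | methyl 5-(2-bromo-3-formyl-4-hydroxyphenoxy)-2-methylbenzoate | COC(=O)c1cc(ccc1C)Oc1ccc(O)c(C=O)c1Br | intermediate
18 | methyl 5-[2-bromo-3-formyl-4-(methoxymethoxy)phenoxy]-2-methylbenzoate | COC(=O)c1cc(ccc1C)Oc1ccc(OCOC)c(C=O)c1Br | intermediate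
19 | 5-[2-bromo-3-formyl-4-(methoxymethoxy)phenoxy]-2-methylbenzoic acid | OC(=O)c1cc(ccc1C)Oc1ccc(OCOC)c(C=O)c1Br | intermediate
20 | 2,4,6-trichlorobenzoic mixed anhydride of 19 | O=C(OC(=O)c1cc(ccc1C)Oc1ccc(OCOC)c(C=O)c1Br)c1c(Cl)cc(Cl)cc1Cl | intermediate
21 | seco ester: ring B bromide, (Z)-alkenyl pinacolboronate, both oxygens as MOM ethers | CCCCC[C@H](OC(=O)c1cc(ccc1C)Oc1ccc(OCOC)c(C=O)c1Br)[C@@H](OCOC)/C=C\B1OC(C)(C)C(C)(C)O1 | intermediate
22 | bis-MOM 12-membered macrolactone, Z-alkene, S,S | CCCCC[C@@H]1OC(=O)c2cc(ccc2C)Oc2ccc(OCOC)c(C=O)c2/C=C\[C@@H]1OCOC | intermediate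
23 | CNP0238900.1 | CCCCC[C@@H]1OC(=O)c2cc(ccc2C)Oc2ccc(O)c(C=O)c2/C=C\[C@@H]1O | target

**Count**
Total steps: 14.
Longest linear sequence: 9 (steps 1–6, 12, 13, 14). The aryl branch contributes steps 7–11.

**Steps most likely to fail**

1. Step 13. Chain growth between molecules, loss of boron by protonolysis before transmetalation, or sluggish insertion at the doubly flanked C–Br bond could starve the ring closure.
   - The fallback moves the ring closure to the ester bond and sets out from boronate 11 and bromide 18.
   - These are coupled intermolecularly at ordinary concentration (Pd2(dba)3, SPhos, K3PO4, THF/H2O, 60 °C) to the Z-styrenyl methyl ester F1.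
   - Bu4NF buffered with AcOH in THF frees the carbinol to give the hydroxy ester F2, and LiOH in THF/H2O gives the seco acid F3.
   - Shiina macrolactonization (2-methyl-6-nitrobenzoic anhydride, DMAP, toluene, slow addition) closes the 12-membered lactone and comes back to the route at 22.

2. Step 5. Competing syn addition eroding the Z geometry, a second hydroboration, or inhibition of rhodium by the propargylic acetal oxygens could spoil the boronate.
   - The fallback fixes the geometry by syn-hydrometalation of a boron-capped alkyne and sets out from 10.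
   - n-BuLi in THF at −78 °C, then 2-isopropoxy-4,4,5,5-tetramethyl-1,3,2-dioxaborolane and HCl in Et2O, give the alkynylboronate F4.
   - Cp2Zr(H)Cl in THF adds syn with zirconium on the boron-bearing carbon. Water then replaces zirconium by hydrogen with retention, which comes back to the route at 11.

3. Step 12. Capture of the free hydroxyl by the neighbouring boron with loss of pinacol, or slow acylation of the crowded carbinol by an ortho-substituted benzoyl donor, could block the ester.
   - The fallback makes the ester before boron is present and sets out from aldehyde 9.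
   - Stork–Zhao olefination ([Ph3PCH2I]I, NaN(SiMe3)2, THF/DMPU, −78 °C) gives the Z-alkenyl iodide F5, and PPTS in MeOH gives the iodo alcohol F6.
   - Yamaguchi esterification with 19 gives the iodo bromo seco ester F7.
   - Miyaura borylation (B2pin2, PdCl2(PPh3)2, PPh3, KOPh, toluene, 50 °C) should engage the alkenyl C–I bond well before the hindered aryl C–Br bond, which comes back to the route at 21.

**Further compounds**
F1 | step 13 | methyl 5-{3-formyl-4-(methoxymethoxy)-2-[(1Z,3S,4S)-3-(methoxymethoxy)-4-(triethylsilyloxy)non-1-en-1-yl]phenoxy}-2-methylbenzoate | CCCCC[C@H](O[Si](CC)(CC)CC)[C@@H](OCOC)/C=C\c1c(Oc2ccc(C)c(c2)C(=O)OC)ccc(OCOC)c1C=O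
F2 | step 13 | methyl 5-{3-formyl-2-[(1Z,3S,4S)-4-hydroxy-3-(methoxymethoxy)non-1-en-1-yl]-4-(methoxymethoxy)phenoxy}-2-methylbenzoate | CCCCC[C@H](O)[C@@H](OCOC)/C=C\c1c(Oc2ccc(C)c(c2)C(=O)OC)ccc(OCOC)c1C=O
F3 | step 13 | 5-{3-formyl-2-[(1Z,3S,4S)-4-hydroxy-3-(methoxymethoxy)non-1-en-1-yl]-4-(methoxymethoxy)phenoxy}-2-methylbenzoic acid | CCCCC[C@H](O)[C@@H](OCOC)/C=C\c1c(Oc2ccc(C)c(c2)C(=O)O)ccc(OCOC)c1C=O
F4 | step 5 | 2-[(3S,4S)-3-(methoxymethoxy)-4-(triethylsilyloxy)non-1-yn-1-yl]-4,4,5,5-tetramethyl-1,3,2-dioxaborolane | CCCCC[C@H](O[Si](CC)(CC)CC)[C@@H](OCOC)C#CB1OC(C)(C)C(C)(C)O1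
F5 | step 12 | (1Z,3S,4S)-1-iodo-3-(methoxymethoxy)-4-(triethylsilyloxy)non-1-ene | CCCCC[C@H](O[Si](CC)(CC)CC)[C@@H](OCOC)/C=C\I
F6 | step 12 | (1Z,3S,4S)-1-iodo-3-(methoxymethoxy)non-1-en-4-ol | CCCCC[C@H](O)[C@@H](OCOC)/C=C\I
F7 | step 12 | (1Z,3S,4S)-1-iodo-3-(methoxymethoxy)non-1-en-4-yl 5-[2-bromo-3-formyl-4-(methoxymethoxy)phenoxy]-2-methylbenzoate | CCCCC[C@H](OC(=O)c1cc(ccc1C)Oc1ccc(OCOC)c(C=O)c1Br)[C@@H](OCOC)/C=C\I
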